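**Retrosynthetic overview**
- Target 19 comes from 7‑hydroxybenzofuran 16 by O‑methylation, C3 formylation and removal of two benzyl ethers.
- The feature used: in ring A the C5–C6 bond joins the chain‑bearing C5 to the unsubstituted C6, which sits next to the oxygenated C7 on furan carbon C7a. Cutting C5=C6 of the 4H‑7‑keto tautomer (ring‑closing metathesis transform) opens ring A to the 2‑acryloyl‑3‑(2‑alkylallyl)furan 14.
- 14 comes from the 2,4‑disubstituted furan 10 by α‑formylation, vinyl Grignard addition and oxidation.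
- 10 comes from furylmethyl bromide 5 (Suzuki coupling of 1 with 2, reduction, bromination) and alkenyl Grignard 9 (from pent‑4‑yn‑1‑ol 6).
- Ring order: the furan (ring B) is bought, the aryl ring is attached by cross‑coupling, and ring A is closed last on the furan.

Key step: step 10

Remark: the target is achiral. The only stereocentre on the route, the carbinol carbon of 13, is formed racemic and is erased by the oxidation in step 9. Compounds 1, 2, 6 and 12 are taken as purchased.

**Step 1**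
Reactants: 1 methyl 5‑bromofuran‑3‑carboxylate; 2 [4‑(benzyloxy)‑3‑methoxyphenyl]boronic acid
Product: 3 methyl 5‑[4‑(benzyloxy)‑3‑methoxyphenyl]furan‑3‑carboxylate
Conditions: Pd(PPh3)4 (3 mol %), Na2CO3 (2 M aq.), DME, 85 °C
Reagents that add atoms: none
Why: Suzuki–Miyaura coupling; zerovalent palladium inserts readily into the C–Br bond at the furan α‑carbon, and the methyl ester should survive aqueous carbonate at this temperature.

**Step 2**
Reactants: 3 methyl 5‑[4‑(benzyloxy)‑3‑methoxyphenyl]furan‑3‑carboxylate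
Product: 4 {5‑[4‑(benzyloxy)‑3‑methoxyphenyl]furan‑3‑yl}methanol
Conditions: LiAlH4, THF, 0 °C; H2O work‑up
Reagents that add atoms: none
Why: Hydride reduction of the ester to the primary alcohol; the aryl ethers and the furan are inert to LiAlH4.

**Step 3**
Reactants: 4 {5‑[4‑(benzyloxy)‑3‑methoxyphenyl]furan‑3‑yl}methanol
Product: 5 2‑[4‑(benzyloxy)‑3‑methoxyphenyl]‑4‑(bromomethyl)furan
Conditions: CBr4, PPh3, CH2Cl2, 0 °C; used crude at once
Reagents that add atoms: carbon tetrabromide, BrC(Br)(Br)Br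
Why: The Appel reaction converts the primary furylmethanol to the bromide under neutral conditions, which avoids acid that would ionise the furylmethyl position.

**Step 4**
Reactants: 6 pent‑4‑yn‑1‑ol
Product: 7 4‑bromopent‑4‑en‑1‑ol
Conditions: Et4NBr, HBr, CH2Cl2, 40 °C
Reagents that add atoms: hydrogen bromide, Br
Why: Markovnikov hydrobromination of the terminal alkyne by tetraethylammonium hydrogen dibromide should stop at the 2‑bromo‑1‑alkene, because the vinyl bromide is deactivated toward a second addition.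

**Step 5**
Reactants: 7 4‑bromopent‑4‑en‑1‑ol
Product: 8 {[(4‑bromopent‑4‑en‑1‑yl)oxy]methyl}benzene
Conditions: NaH, BnBr, THF/DMF, 0 °C → rt
Reagents that add atoms: benzyl bromide, BrCc1ccccc1
Why: Williamson ether synthesis on the primary alkoxide; the vinyl bromide does not react with NaH or the alkoxide at this temperature.

**Step 6**
Reactants: 8 {[(4‑bromopent‑4‑en‑1‑yl)oxy]methyl}benzene; 5 2‑[4‑(benzyloxy)‑3‑methoxyphenyl]‑4‑(bromomethyl)furan
Product: 10 2‑[4‑(benzyloxy)‑3‑methoxyphenyl]‑4‑[5‑(benzyloxy)‑2‑methylidenepentyl]furan, via alkenylmagnesium bromide 9 (not isolated)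
Conditions: 8, Mg, THF, 45 °C; then 5, CuBr·SMe2 (10 mol %), THF, −30 → 0 °C
Reagents that add atoms: magnesium, [Mg] (kept only in intermediate 9)
Why: Grignard formation followed by copper‑catalysed (Kochi‑type) sp2–sp3 cross‑coupling; an alkenyl Grignard reagent displaces a primary benzylic‑type bromide cleanly under monovalent copper catalysis.

**Step 7**
Reactants: 10 2‑[4‑(benzyloxy)‑3‑methoxyphenyl]‑4‑[5‑(benzyloxy)‑2‑methylidenepentyl]furan
Product: 11 5‑[4‑(benzyloxy)‑3‑methoxyphenyl]‑3‑[5‑(benzyloxy)‑2‑methylidenepentyl]furan‑2‑carbaldehyde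
Conditions: POCl3, DMF, 0 °C → rt; then H2O
Reagents that add atoms: N,N‑dimethylformamide, CN(C)C=O (formyl carbon); water, O (carbonyl oxygen on hydrolysis)
Why: Vilsmeier–Haack formylation; the single free furan α‑position is far more nucleophilic than the isolated 1,1‑disubstituted alkene or the dialkoxyarene, so substitution should occur there at low temperature.

**Step 8**
Reactants: 11 5‑[4‑(benzyloxy)‑3‑methoxyphenyl]‑3‑[5‑(benzyloxy)‑2‑methylidenepentyl]furan‑2‑carbaldehyde; 12 vinylmagnesium bromide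
Product: 13 rac‑1‑{5‑[4‑(benzyloxy)‑3‑methoxyphenyl]‑3‑[5‑(benzyloxy)‑2‑methylidenepentyl]furan‑2‑yl}prop‑2‑en‑1‑ol
Conditions: THF, −78 → 0 °C; H2O work‑up
Reagents that add atoms: none
Why: Grignard 1,2‑addition to the aldehyde; the carbinol stereocentre forms racemic, which is acceptable because the next step removes it.

**Step 9**
Reactants: 13 rac‑1‑{5‑[4‑(benzyloxy)‑3‑methoxyphenyl]‑3‑[5‑(benzyloxy)‑2‑methylidenepentyl]furan‑2‑yl}prop‑2‑en‑1‑ol
Product: 14 1‑{5‑[4‑(benzyloxy)‑3‑methoxyphenyl]‑3‑[5‑(benzyloxy)‑2‑methylidenepentyl]furan‑2‑yl}prop‑2‑en‑1‑one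
Conditions: MnO2 (activated, excess), CH2Cl2, rt; filtered and used at once
Reagents that add atoms: none
Why: MnO2 oxidation is selective for the doubly activated (allylic and furylic) alcohol and leaves the benzyl ethers and the isolated alkene untouched.

**Step 10**
Reactants: 14 1‑{5‑[4‑(benzyloxy)‑3‑methoxyphenyl]‑3‑[5‑(benzyloxy)‑2‑methylidenepentyl]furan‑2‑yl}prop‑2‑en‑1‑one
Product: 16 2‑[4‑(benzyloxy)‑3‑methoxyphenyl]‑5‑[3‑(benzyloxy)propyl]‑1‑benzofuran‑7‑ol, via benzofuran‑7(4H)‑one 15 (not isolated)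
Conditions: second‑generation Grubbs catalyst [RuCl2(=CHPh)(H2IMes)(PCy3)] (5 mol %), CH2Cl2 (0.005 M), 40 °C; then Et3N (cat.), rt
Reagents that add atoms: none
Why: The ruthenium benzylidene exchanges onto one of the two terminal alkenes of 14, the new alkylidene adds intramolecularly to the other alkene to give a ruthenacyclobutane, and cycloreversion forms the C5=C6 bond with loss of ethylene; this is the known ring‑closing metathesis of dienones to keto tautomers of phenols. Ring A closes as a six‑membered carbocycle fused to the furan, between the acryloyl CH= (future C6) and the substituted alkene carbon of the 2‑alkylallyl arm (future C5), the two arms being held side by side on adjacent furan carbons. The first product, ketone 15, has acidic C4–H2 (furylic and γ to the enone carbonyl) and should enolise to the aromatic 7‑hydroxybenzofuran 16, which makes the closure irreversible. No stereocentre is formed. The step needs ring closure to outrun cross‑metathesis or oligomerisation of the vinyl ketone and ruthenium hydride migration of the skipped 1,1‑disubstituted alkene; the adjacent placement of the arms, high dilution and the aromatisation sink favour closure, and a short reaction time (with 1,4‑benzoquinone if needed) limits alkene migration. The substitution pattern of ring A (oxygen at C7, chain at C5, hydrogen at C4 and C6) is fixed by the connectivity of 14, so no arene substitution chemistry is required.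

**Step 11**
Reactants: 16 2‑[4‑(benzyloxy)‑3‑methoxyphenyl]‑5‑[3‑(benzyloxy)propyl]‑1‑benzofuran‑7‑ol
Product: 17 2‑[4‑(benzyloxy)‑3‑methoxyphenyl]‑5‑[3‑(benzyloxy)propyl]‑7‑methoxy‑1‑benzofuran
Conditions: MeI, K2CO3, acetone, 50 °C
Reagents that add atoms: iodomethane, CI
Why: Williamson O‑methylation of the only free phenol; no other acidic or nucleophilic site is present.

**Step 12**
Reactants: 17 2‑[4‑(benzyloxy)‑3‑methoxyphenyl]‑5‑[3‑(benzyloxy)propyl]‑7‑methoxy‑1‑benzofuran
Product: 18 2‑[4‑(benzyloxy)‑3‑methoxyphenyl]‑5‑[3‑(benzyloxy)propyl]‑7‑methoxy‑1‑benzofuran‑3‑carbaldehyde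
Conditions: POCl3, DMF, 0 → 70 °C; then H2O
Reagents that add atoms: N,N‑dimethylformamide, CN(C)C=O (formyl carbon); water, O (carbonyl oxygen on hydrolysis)
Why: Vilsmeier–Haack formylation; with C2 blocked by the aryl group, C3 of the benzofuran (enol ether β‑carbon conjugated with the aryl ring) is the most nucleophilic position, ahead of the anisole‑type carbons.

**Step 13**
Reactants: 18 2‑[4‑(benzyloxy)‑3‑methoxyphenyl]‑5‑[3‑(benzyloxy)propyl]‑7‑methoxy‑1‑benzofuran‑3‑carbaldehyde
Product: 19 2‑(4‑hydroxy‑3‑methoxyphenyl)‑5‑(3‑hydroxypropyl)‑7‑methoxy‑1‑benzofuran‑3‑carbaldehyde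
Conditions: BCl3 (1 M in CH2Cl2), C6HMe5, CH2Cl2, −78 → 0 °C; then H2O
Reagents that add atoms: none
Why: Lewis acid debenzylation with BCl3, with pentamethylbenzene as a non‑basic scavenger for the benzyl cation, should cleave the aryl and the primary alkyl benzyl ether at low temperature without reducing the aldehyde or cleaving the methyl ethers, neither of which is ortho to a carbonyl.

**Compound list**
1 | methyl 5‑bromofuran‑3‑carboxylate | COC(=O)c1coc(Br)c1 | starting material
2 | [4‑(benzyloxy)‑3‑methoxyphenyl]boronic acid | COc1cc(B(O)O)ccc1OCc1ccccc1 | starting material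
3 | methyl 5‑[4‑(benzyloxy)‑3‑methoxyphenyl]furan‑3‑carboxylate | COC(=O)c1coc(-c2ccc(OCc3ccccc3)c(OC)c2)c1 | intermediate
4 | {5‑[4‑(benzyloxy)‑3‑methoxyphenyl]furan‑3‑yl}methanol | OCc1coc(-c2ccc(OCc3ccccc3)c(OC)c2)c1 | intermediate
5 | 2‑[4‑(benzyloxy)‑3‑methoxyphenyl]‑4‑(bromomethyl)furan | BrCc1coc(-c2ccc(OCc3ccccc3)c(OC)c2)c1 | intermediate
6 | pent‑4‑yn‑1‑ol | C#CCCCO | starting material
7 | 4‑bromopent‑4‑en‑1‑ol | C=C(Br)CCCO | intermediate
8 | {[(4‑bromopent‑4‑en‑1‑yl)oxy]methyl}benzene | C=C(Br)CCCOCc1ccccc1 | intermediate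
9 | [5‑(benzyloxy)pent‑1‑en‑2‑yl]magnesium bromide | C=C([Mg]Br)CCCOCc1ccccc1 | intermediate (not isolated)
10 | 2‑[4‑(benzyloxy)‑3‑methoxyphenyl]‑4‑[5‑(benzyloxy)‑2‑methylidenepentyl]furan | C=C(CCCOCc1ccccc1)Cc1coc(-c2ccc(OCc3ccccc3)c(OC)c2)c1 | intermediate
11 | 5‑[4‑(benzyloxy)‑3‑methoxyphenyl]‑3‑[5‑(benzyloxy)‑2‑methylidenepentyl]furan‑2‑carbaldehyde | O=Cc1oc(-c2ccc(OCc3ccccc3)c(OC)c2)cc1CC(=C)CCCOCc1ccccc1 | intermediate
12 | vinylmagnesium bromide | C=C[Mg]Br | starting material
13 | rac‑1‑{5‑[4‑(benzyloxy)‑3‑methoxyphenyl]‑3‑[5‑(benzyloxy)‑2‑methylidenepentyl]furan‑2‑yl}prop‑2‑en‑1‑ol (racemic at the carbinol carbon) | C=CC(O)c1oc(-c2ccc(OCc3ccccc3)c(OC)c2)cc1CC(=C)CCCOCc1ccccc1 | intermediate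
14 | 1‑{5‑[4‑(benzyloxy)‑3‑methoxyphenyl]‑3‑[5‑(benzyloxy)‑2‑methylidenepentyl]furan‑2‑yl}prop‑2‑en‑1‑one | C=CC(=O)c1oc(-c2ccc(OCc3ccccc3)c(OC)c2)cc1CC(=C)CCCOCc1ccccc1 | intermediate
15 | 2‑[4‑(benzyloxy)‑3‑methoxyphenyl]‑5‑[3‑(benzyloxy)propyl]‑1‑benzofuran‑7(4H)‑one | O=C1C=C(CCCOCc2ccccc2)Cc2cc(-c3ccc(OCc4ccccc4)c(OC)c3)oc12 | intermediate (not isolated)
16 | 2‑[4‑(benzyloxy)‑3‑methoxyphenyl]‑5‑[3‑(benzyloxy)propyl]‑1‑benzofuran‑7‑ol | Oc1cc(CCCOCc2ccccc2)cc2cc(-c3ccc(OCc4ccccc4)c(OC)c3)oc12 | intermediate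
17 | 2‑[4‑(benzyloxy)‑3‑methoxyphenyl]‑5‑[3‑(benzyloxy)propyl]‑7‑methoxy‑1‑benzofuran | COc1cc(CCCOCc2ccccc2)cc2cc(-c3ccc(OCc4ccccc4)c(OC)c3)oc12 | intermediate
18 | 2‑[4‑(benzyloxy)‑3‑methoxyphenyl]‑5‑[3‑(benzyloxy)propyl]‑7‑methoxy‑1‑benzofuran‑3‑carbaldehyde | COc1cc(CCCOCc2ccccc2)cc2c(C=O)c(-c3ccc(OCc4ccccc4)c(OC)c3)oc12 | intermediate
19 | 2‑(4‑hydroxy‑3‑methoxyphenyl)‑5‑(3‑hydroxypropyl)‑7‑methoxy‑1‑benzofuran‑3‑carbaldehyde | COc1cc(-c2oc3c(OC)cc(CCCO)cc3c2C=O)ccc1O | target

**Step count**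
Total: 13 steps. Longest linear sequence: 11 steps (steps 1, 2, 3, 6, 7, 8, 9, 10, 11, 12, 13).

**Steps most likely to fail**

Step 10. The vinyl ketone may oligomerise or deactivate the catalyst before ring closure, or the skipped 1,1‑disubstituted alkene may migrate into conjugation with the furan so that no six‑membered closure is possible. The fallback sets out from allylic alcohol 13 and carries out the metathesis before the oxidation. The dienol, which lacks the electron‑poor enone, is closed with the second‑generation Grubbs catalyst in dilute CH2Cl2 to give rac‑2‑[4‑(benzyloxy)‑3‑methoxyphenyl]‑5‑[3‑(benzyloxy)propyl]‑4,7‑dihydro‑1‑benzofuran‑7‑ol F1. This is kept free of acid, since it would otherwise lose water to a deoxygenated benzofuran, and is oxidised directly with MnO2 in CH2Cl2 to ketone 15, which tautomerises to phenol 16, where the route is rejoined.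

Step 6. The electron‑rich furylmethyl bromide may decompose on handling, or halogen–metal exchange and Wurtz‑type homocoupling may consume both partners. The fallback sets out from alcohol 4 and Grignard reagent 9 and replaces the copper/Grignard coupling by a palladium‑catalysed Suzuki–Miyaura sp3–sp2 coupling. Alcohol 4 is converted with MsCl, Et3N and LiCl in THF into the more stable 2‑[4‑(benzyloxy)‑3‑methoxyphenyl]‑4‑(chloromethyl)furan F2. Reagent 9 is quenched with 2‑isopropoxy‑4,4,5,5‑tetramethyl‑1,3,2‑dioxaborolane to give 2‑[5‑(benzyloxy)pent‑1‑en‑2‑yl]‑4,4,5,5‑tetramethyl‑1,3,2‑dioxaborolane F3. The two are coupled with PdCl2(dppf) and K3PO4 in THF/H2O at 60 °C to give furan 10, where the route is rejoined.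

Step 13. The primary alkyl benzyl ether may cleave incompletely at low temperature, while warming may cost a methyl ether through boron chelation next to the freed phenol. The fallback sets out from 17 and removes the benzyl groups before the aldehyde is present. Hydrogenolysis (H2, Pd/C, EtOAc, rt) gives 4‑[5‑(3‑hydroxypropyl)‑7‑methoxy‑1‑benzofuran‑2‑yl]‑2‑methoxyphenol F4. Acetylation (Ac2O, pyridine) gives 3‑[2‑(4‑acetoxy‑3‑methoxyphenyl)‑7‑methoxy‑1‑benzofuran‑5‑yl]propyl acetate F5, which protects both hydroxyl groups from the chloroiminium reagent. Vilsmeier–Haack formylation (POCl3, DMF) gives 3‑[2‑(4‑acetoxy‑3‑methoxyphenyl)‑3‑formyl‑7‑methoxy‑1‑benzofuran‑5‑yl]propyl acetate F6. Methanolysis (K2CO3, MeOH, rt) then gives target 19.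

**Further compounds**
F1 | step 10 | rac‑2‑[4‑(benzyloxy)‑3‑methoxyphenyl]‑5‑[3‑(benzyloxy)propyl]‑4,7‑dihydro‑1‑benzofuran‑7‑ol | OC1C=C(CCCOCc2ccccc2)Cc2cc(-c3ccc(OCc4ccccc4)c(OC)c3)oc12
F2 | step 6 | 2‑[4‑(benzyloxy)‑3‑methoxyphenyl]‑4‑(chloromethyl)furan | ClCc1coc(-c2ccc(OCc3ccccc3)c(OC)c2)c1
F3 | step 6 | 2‑[5‑(benzyloxy)pent‑1‑en‑2‑yl]‑4,4,5,5‑tetramethyl‑1,3,2‑dioxaborolane | C=C(CCCOCc1ccccc1)B1OC(C)(C)C(C)(C)O1
F4 | step 13 | 4‑[5‑(3‑hydroxypropyl)‑7‑methoxy‑1‑benzofuran‑2‑yl]‑2‑methoxyphenol | COc1cc(CCCO)cc2cc(-c3ccc(O)c(OC)c3)oc12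
F5 | step 13 | 3‑[2‑(4‑acetoxy‑3‑methoxyphenyl)‑7‑methoxy‑1‑benzofuran‑5‑yl]propyl acetate | COc1cc(CCCOC(C)=O)cc2cc(-c3ccc(OC(C)=O)c(OC)c3)oc12
F6 | step 13 | 3‑[2‑(4‑acetoxy‑3‑methoxyphenyl)‑3‑formyl‑7‑methoxy‑1‑benzofuran‑5‑yl]propyl acetate | COc1cc(CCCOC(C)=O)cc2c(C=O)c(-c3ccc(OC(C)=O)c(OC)c3)oc12
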